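**Retrosynthetic overview**
- Target ⇒ its tetrakis-MOM ether; the phenols are freed last, after the stereocentre and the three prenyl groups are in place.
- Ring C is formed last: the O1–C2 bond by intramolecular Mitsunobu etherification (inversion) of a (3R)-β-hydroxy ketone carrying one free ortho-phenol on ring A.
- The β-hydroxy ketone is cut at C4–C4a: a ring-A aryllithium adds to an (R)-β-silyloxy Weinreb amide carrying ring B.
- The Weinreb amide comes from an aryl β-keto ester; its ketone is reduced by a ketoreductase, which sets the only stereocentre.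
- Rings A and B are bought as phloroglucinol and resorcinol and elaborated by MOM protection and directed ortho-lithiation (prenyl, prenyl/acyl).

Assumption: the target is the (2S)-flavanone encoded by the SMILES; prenyl = 3-methylbut-2-en-1-yl, MOM = methoxymethyl, TBS = tert-butyldimethylsilyl.

**Step 1**
Reactants: 1 resorcinol
Product: 2 1,3-bis(methoxymethoxy)benzene
Conditions: MOMCl, i-Pr2NEt, CH2Cl2, 0 °C → rt
Reagents that add atoms: chloromethyl methyl ether (MOMCl), COCCl
Why: O-alkylation of both phenols by the reactive α-chloro ether (acetal formation) is fast and clean, and the MOM ethers are the ortho-directing groups needed for the next two lithiations.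

**Step 2**
Reactants: 2 1,3-bis(methoxymethoxy)benzene; 3 prenyl bromide (1-bromo-3-methylbut-2-ene)
Product: 5 1,3-bis(methoxymethoxy)-2-prenylbenzene, via aryllithium 4 (not isolated)
Conditions: n-BuLi, THF, 0 °C → rt; CuI (10 mol%), 3, −78 °C → rt
Reagents that add atoms: none
Why: Directed ortho-metalation removes the C2–H flanked by two OMOM groups, and the aryl metal is alkylated at the primary carbon of the allylic bromide (SN2, copper catalysis suppresses SN2').

**Step 3**
Reactants: 5 1,3-bis(methoxymethoxy)-2-prenylbenzene; 6 N-methoxy-N-methylacetamide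
Product: 8 1-[2,4-bis(methoxymethoxy)-3-prenylphenyl]ethan-1-one, via aryllithium 7 (not isolated)
Conditions: n-BuLi, TMEDA, THF, 0 °C; 6, −78 → 0 °C; H2O
Reagents that add atoms: none
Why: A second directed ortho-metalation at C4 (C4 and C6 are equivalent) is followed by Weinreb ketone synthesis, whose chelated tetrahedral adduct prevents over-addition.

**Step 4**
Reactants: 8 1-[2,4-bis(methoxymethoxy)-3-prenylphenyl]ethan-1-one; 9 diethyl carbonate
Product: 10 ethyl 3-[2,4-bis(methoxymethoxy)-3-prenylphenyl]-3-oxopropanoate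
Conditions: NaH, 9 (excess), THF, reflux; AcOH
Reagents that add atoms: none
Why: Crossed Claisen condensation of the methyl ketone enolate with diethyl carbonate is driven by irreversible deprotonation of the β-keto ester, and the acetals and the trisubstituted alkene are inert to NaH.

**Step 5**
Reactants: 10 ethyl 3-[2,4-bis(methoxymethoxy)-3-prenylphenyl]-3-oxopropanoate
Product: 11 ethyl (3R)-3-[2,4-bis(methoxymethoxy)-3-prenylphenyl]-3-hydroxypropanoate
Conditions: (R)-selective ketoreductase (KRED, NADPH-dependent alcohol dehydrogenase), NADP+ (cat.), i-PrOH/KPi buffer pH 7.0 (1:4), MgSO4 (2 mM), 30 °C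
Reagents that add atoms: none
Why: Enzymatic asymmetric ketone reduction: an anti-Prelog ketoreductase picked from a screening panel delivers hydride to one face of the aryl ketone and sets the only stereocentre as 3R, propan-2-ol recycles the cofactor, and alkene, ester and acetals are untouched at pH 7.

**Step 6**
Reactants: 11 ethyl (3R)-3-[2,4-bis(methoxymethoxy)-3-prenylphenyl]-3-hydroxypropanoate
Product: 12 (3R)-3-[2,4-bis(methoxymethoxy)-3-prenylphenyl]-3-hydroxy-N-methoxy-N-methylpropanamide
Conditions: MeNHOMe·HCl, i-PrMgCl, THF, −20 → 0 °C; aq. NH4Cl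
Reagents that add atoms: N,O-dimethylhydroxylamine hydrochloride, CNOC.Cl
Why: Weinreb amidation of the ester by the magnesium amide made in the flask proceeds with the alcohol held as its magnesium alkoxide, which blocks β-elimination and leaves the stereocentre untouched.

**Step 7**
Reactants: 12 (3R)-3-[2,4-bis(methoxymethoxy)-3-prenylphenyl]-3-hydroxy-N-methoxy-N-methylpropanamide
Product: 13 (3R)-3-[2,4-bis(methoxymethoxy)-3-prenylphenyl]-3-[(tert-butyldimethylsilyl)oxy]-N-methoxy-N-methylpropanamide
Conditions: TBSCl, imidazole, DMAP (cat.), DMF, 35 °C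
Reagents that add atoms: tert-butyldimethylsilyl chloride (TBSCl), CC(C)(C)[Si](C)(C)Cl
Why: Silylation of the secondary benzylic alcohol masks the acidic OH before the organolithium coupling and removes retro-aldol pathways, with the configuration unchanged.

**Step 8**
Reactants: 14 phloroglucinol
Product: 15 1,3,5-tris(methoxymethoxy)benzene
Conditions: NaH, MOMCl, DMF, 0 °C → rt
Reagents that add atoms: chloromethyl methyl ether (MOMCl), COCCl
Why: Threefold O-alkylation of the phenoxide by the hard α-chloro ether (O- rather than C-alkylation) installs the protecting and directing groups on ring A.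

**Step 9**
Reactants: 15 1,3,5-tris(methoxymethoxy)benzene; 3 prenyl bromide
Product: 17 1,3,5-tris(methoxymethoxy)-2-prenylbenzene, via aryllithium 16 (not isolated)
Conditions: n-BuLi, THF, 0 °C → rt; CuI (10 mol%), 3, −78 °C → rt
Reagents that add atoms: none
Why: Directed ortho-metalation between two OMOM groups followed by SN2 allylic alkylation, as in step 2.

**Step 10**
Reactants: 17 1,3,5-tris(methoxymethoxy)-2-prenylbenzene; 3 prenyl bromide
Product: 19 1,3,5-tris(methoxymethoxy)-2,4-diprenylbenzene, via aryllithium 18 (not isolated)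
Conditions: n-BuLi, THF, 0 °C → rt; CuI (10 mol%), 3, −78 °C → rt
Reagents that add atoms: none
Why: The two remaining ring hydrogens are equivalent and each lies between two OMOM groups, so a second directed ortho-metalation and allylic alkylation gives a single diprenyl arene.

**Step 11**
Reactants: 19 1,3,5-tris(methoxymethoxy)-2,4-diprenylbenzene; 13 the (3R)-silyloxy Weinreb amide
Product: 21 (3R)-3-[2,4-bis(methoxymethoxy)-3-prenylphenyl]-3-[(tert-butyldimethylsilyl)oxy]-1-[2,4,6-tris(methoxymethoxy)-3,5-diprenylphenyl]propan-1-one, via aryllithium 20 (not isolated)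
Conditions: n-BuLi, THF, 0 °C; 13, −78 → −20 °C; H2O
Reagents that add atoms: none
Why: Directed ortho-metalation of the last ring hydrogen and Weinreb ketone synthesis form the C4–C4a bond by single addition, and the stereocentre, being β to the new carbonyl, cannot epimerise.

**Step 12**
Reactants: 21 the tris-MOM ring-A ketone
Product: 22 (3R)-3-[2,4-bis(methoxymethoxy)-3-prenylphenyl]-3-[(tert-butyldimethylsilyl)oxy]-1-[2-hydroxy-4,6-bis(methoxymethoxy)-3,5-diprenylphenyl]propan-1-one
Conditions: MgBr2·OEt2 (3 equiv), Et2O/toluene, 0 °C → rt; H2O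
Reagents that add atoms: none
Why: Chelation-controlled acetal cleavage: MgBr2 is held between the ketone oxygen and one flanking ortho OMOM group so that bromide opens only that MOM ether, while the non-chelated MOM ethers, the silyl ether and the alkenes stay intact and no Brønsted acid reaches the electron-rich benzylic C–O bond.

**Step 13**
Reactants: 22 the mono-phenol silyl ether
Product: 23 (3R)-3-[2,4-bis(methoxymethoxy)-3-prenylphenyl]-3-hydroxy-1-[2-hydroxy-4,6-bis(methoxymethoxy)-3,5-diprenylphenyl]propan-1-one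
Conditions: HF·pyridine, pyridine, THF, 0 °C → rt
Reagents that add atoms: none
Why: Fluoride-mediated desilylation under buffered, weakly acidic conditions removes the TBS group without base (no retro-aldol, no E1cB) and without ionising the benzylic carbinol, so 3R is kept.

**Step 14**
Reactants: 23 the (3R)-β-hydroxy ketone
Product: 24 (2S)-2-[2,4-bis(methoxymethoxy)-3-prenylphenyl]-5,7-bis(methoxymethoxy)-6,8-diprenyl-2,3-dihydro-4H-chromen-4-one
Conditions: PPh3, DIAD (slow addition), toluene (0.02 M), 0 °C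
Reagents that add atoms: none
Why: Intramolecular Mitsunobu etherification: the acidic ortho-acyl phenol displaces the alkoxyphosphonium in a 6-exo SN2 step with inversion, which closes ring C and turns 3R into 2S.

**Step 15**
Reactants: 24 the (2S)-tetrakis-MOM flavanone
Product: 25 (2S)-2-[2,4-dihydroxy-3-prenylphenyl]-5,7-dihydroxy-6,8-diprenyl-2,3-dihydro-4H-chromen-4-one (CNP0129172.1)
Conditions: HCl (1.25 M in MeOH), 35 °C, stopped at full conversion
Reagents that add atoms: none
Why: Acid-catalysed transacetalisation of the four aryl MOM ethers to dimethoxymethane frees the phenols under the standard conditions for prenylated flavonoids, kept mild and short so that neither prenyl–phenol cyclisation nor ring opening at C2 sets in.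

**Compound list**
1 | resorcinol | Oc1cccc(O)c1 | starting material
2 | 1,3-bis(methoxymethoxy)benzene | COCOc1cccc(OCOC)c1 | intermediate
3 | prenyl bromide (1-bromo-3-methylbut-2-ene) | CC(C)=CCBr | starting material
4 | [2,6-bis(methoxymethoxy)phenyl]lithium | [Li]c1c(OCOC)cccc1OCOC | intermediate
5 | 1,3-bis(methoxymethoxy)-2-prenylbenzene | CC(C)=CCc1c(OCOC)cccc1OCOC | intermediate
6 | N-methoxy-N-methylacetamide | CC(=O)N(C)OC | starting material
7 | [2,4-bis(methoxymethoxy)-3-prenylphenyl]lithium | [Li]c1ccc(OCOC)c(CC=C(C)C)c1OCOC | intermediate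
8 | 1-[2,4-bis(methoxymethoxy)-3-prenylphenyl]ethan-1-one | CC(=O)c1ccc(OCOC)c(CC=C(C)C)c1OCOC | intermediate
9 | diethyl carbonate | CCOC(=O)OCC | starting material
10 | ethyl 3-[2,4-bis(methoxymethoxy)-3-prenylphenyl]-3-oxopropanoate | CCOC(=O)CC(=O)c1ccc(OCOC)c(CC=C(C)C)c1OCOC | intermediate
11 | ethyl (3R)-3-[2,4-bis(methoxymethoxy)-3-prenylphenyl]-3-hydroxypropanoate | CCOC(=O)C[C@@H](O)c1ccc(OCOC)c(CC=C(C)C)c1OCOC | intermediate
12 | (3R)-3-[2,4-bis(methoxymethoxy)-3-prenylphenyl]-3-hydroxy-N-methoxy-N-methylpropanamide | CON(C)C(=O)C[C@@H](O)c1ccc(OCOC)c(CC=C(C)C)c1OCOC | intermediate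
13 | (3R)-3-[2,4-bis(methoxymethoxy)-3-prenylphenyl]-3-[(tert-butyldimethylsilyl)oxy]-N-methoxy-N-methylpropanamide | CON(C)C(=O)C[C@@H](O[Si](C)(C)C(C)(C)C)c1ccc(OCOC)c(CC=C(C)C)c1OCOC | intermediate
14 | phloroglucinol | Oc1cc(O)cc(O)c1 | starting material
15 | 1,3,5-tris(methoxymethoxy)benzene | COCOc1cc(OCOC)cc(OCOC)c1 | intermediate
16 | [2,4,6-tris(methoxymethoxy)phenyl]lithium | [Li]c1c(OCOC)cc(OCOC)cc1OCOC | intermediate
17 | 1,3,5-tris(methoxymethoxy)-2-prenylbenzene | CC(C)=CCc1c(OCOC)cc(OCOC)cc1OCOC | intermediate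
18 | [2,4,6-tris(methoxymethoxy)-3-prenylphenyl]lithium | [Li]c1c(OCOC)cc(OCOC)c(CC=C(C)C)c1OCOC | intermediate
19 | 1,3,5-tris(methoxymethoxy)-2,4-diprenylbenzene | CC(C)=CCc1c(OCOC)cc(OCOC)c(CC=C(C)C)c1OCOC | intermediate
20 | [2,4,6-tris(methoxymethoxy)-3,5-diprenylphenyl]lithium | CC(C)=CCc1c(OCOC)c([Li])c(OCOC)c(CC=C(C)C)c1OCOC | intermediate
21 | (3R)-3-[2,4-bis(methoxymethoxy)-3-prenylphenyl]-3-[(tert-butyldimethylsilyl)oxy]-1-[2,4,6-tris(methoxymethoxy)-3,5-diprenylphenyl]propan-1-one | O=C(C[C@@H](O[Si](C)(C)C(C)(C)C)c1ccc(OCOC)c(CC=C(C)C)c1OCOC)c1c(OCOC)c(CC=C(C)C)c(OCOC)c(CC=C(C)C)c1OCOC | intermediate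
22 | (3R)-3-[2,4-bis(methoxymethoxy)-3-prenylphenyl]-3-[(tert-butyldimethylsilyl)oxy]-1-[2-hydroxy-4,6-bis(methoxymethoxy)-3,5-diprenylphenyl]propan-1-one | O=C(C[C@@H](O[Si](C)(C)C(C)(C)C)c1ccc(OCOC)c(CC=C(C)C)c1OCOC)c1c(O)c(CC=C(C)C)c(OCOC)c(CC=C(C)C)c1OCOC | intermediate
23 | (3R)-3-[2,4-bis(methoxymethoxy)-3-prenylphenyl]-3-hydroxy-1-[2-hydroxy-4,6-bis(methoxymethoxy)-3,5-diprenylphenyl]propan-1-one | O=C(C[C@@H](O)c1ccc(OCOC)c(CC=C(C)C)c1OCOC)c1c(O)c(CC=C(C)C)c(OCOC)c(CC=C(C)C)c1OCOC | intermediate
24 | (2S)-2-[2,4-bis(methoxymethoxy)-3-prenylphenyl]-5,7-bis(methoxymethoxy)-6,8-diprenyl-2,3-dihydro-4H-chromen-4-one | CC(C)=CCc1c(OCOC)ccc([C@@H]2CC(=O)c3c(OCOC)c(CC=C(C)C)c(OCOC)c(CC=C(C)C)c3O2)c1OCOC | intermediate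
25 | (2S)-2-[2,4-dihydroxy-3-prenylphenyl]-5,7-dihydroxy-6,8-diprenyl-2,3-dihydro-4H-chromen-4-one (CNP0129172.1) | CC(C)=CCc1c(O)ccc([C@@H]2CC(=O)c3c(O)c(CC=C(C)C)c(O)c(CC=C(C)C)c3O2)c1O | target

**Totals**
Total step count: 15.
Longest linear sequence: 12 steps (steps 1–7 and 11–15, from resorcinol); the ring-A branch (steps 8–10) joins at step 11.

**Three steps most likely to fail**

Step 14 (Mitsunobu ring closure). The carbinol is an electron-rich benzylic alcohol β to a ketone, so partial ionisation or E1cB loss to the chalcone would erode the ee. The fallback sets out from 23 and comes back at 24. K2CO3 in MeOH at 40 °C dehydrates 23 to the 2'-hydroxychalcone F1, which is not isolated and closes by oxa-Michael addition to the racemic flavanone F2. A kinetic resolution by asymmetric transfer hydrogenation (Cp*RhCl(TsDPEN), HCO2H/Et3N, EtOAc, rt) then follows. The TsDPEN antipode that consumes the 2R ketone is fixed on a trial run by chiral HPLC. It reduces the unwanted enantiomer to the cis-(2R,4R)-flavan-4-ol F3, which is removed by chromatography, and leaves 24 at about 55% conversion.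

Step 12 (selective cleavage of one ortho MOM ether). The Lewis acid may attack other acetals or the benzylic silyl ether. The fallback sets out from aryllithium 20 (made from 19) and aryllithium 7 (made from 5) and comes back at 24, bypassing 21–23. Aryllithium 20 is acylated with (E)-3-(dimethylamino)-N-methoxy-N-methylacrylamide to the enaminone F4. Brief methanolic HCl at rt removes one chelated ortho MOM group of this achiral, robust ketone, and the phenol closes with loss of dimethylamine to the chromone F5. Aryllithium 7 is quenched with B(OiPr)3 and then water to give the boronic acid F6. Rhodium-catalysed asymmetric 1,4-addition of F6 to F5 ([Rh(OH)(cod)]2, MeO-F12-BIPHEP, toluene/H2O, 50 °C) gives 24 directly; the ligand antipode that delivers the 2S sense is chosen on the first run.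

Step 11 (hindered aryllithium with an enolisable β-silyloxy Weinreb amide). Slow addition or α-deprotonation with loss of silanolate could win. The fallback sets out from 13 and aryllithium 20 and comes back at 21. i-Bu2AlH (DIBAL-H) in toluene at −78 °C reduces 13 to the (3R)-β-silyloxy aldehyde F7. Aryllithium 20 adds to this far more electrophilic carbonyl at −78 °C to give the diaryl carbinol F8 as both C1 epimers. Dess–Martin periodinane with NaHCO3 in CH2Cl2 oxidises F8 to 21.

**Further compounds**
F1 | step 14 | (E)-3-[2,4-bis(methoxymethoxy)-3-prenylphenyl]-1-[2-hydroxy-4,6-bis(methoxymethoxy)-3,5-diprenylphenyl]prop-2-en-1-one | O=C(/C=C/c1ccc(OCOC)c(CC=C(C)C)c1OCOC)c1c(O)c(CC=C(C)C)c(OCOC)c(CC=C(C)C)c1OCOC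
F2 | step 14 | racemic 2-[2,4-bis(methoxymethoxy)-3-prenylphenyl]-5,7-bis(methoxymethoxy)-6,8-diprenyl-2,3-dihydro-4H-chromen-4-one | CC(C)=CCc1c(OCOC)ccc(C2CC(=O)c3c(OCOC)c(CC=C(C)C)c(OCOC)c(CC=C(C)C)c3O2)c1OCOC
F3 | step 14 | (2R,4R)-2-[2,4-bis(methoxymethoxy)-3-prenylphenyl]-5,7-bis(methoxymethoxy)-6,8-diprenyl-3,4-dihydro-2H-chromen-4-ol | CC(C)=CCc1c(OCOC)ccc([C@H]2C[C@@H](O)c3c(OCOC)c(CC=C(C)C)c(OCOC)c(CC=C(C)C)c3O2)c1OCOC
F4 | step 12 | (E)-3-(dimethylamino)-1-[2,4,6-tris(methoxymethoxy)-3,5-diprenylphenyl]prop-2-en-1-one | CN(C)/C=C/C(=O)c1c(OCOC)c(CC=C(C)C)c(OCOC)c(CC=C(C)C)c1OCOC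
F5 | step 12 | 5,7-bis(methoxymethoxy)-6,8-diprenyl-4H-chromen-4-one | O=c1ccoc2c(CC=C(C)C)c(OCOC)c(CC=C(C)C)c(OCOC)c12
F6 | step 12 | [2,4-bis(methoxymethoxy)-3-prenylphenyl]boronic acid | OB(O)c1ccc(OCOC)c(CC=C(C)C)c1OCOC
F7 | step 11 | (3R)-3-[2,4-bis(methoxymethoxy)-3-prenylphenyl]-3-[(tert-butyldimethylsilyl)oxy]propanal | O=CC[C@@H](O[Si](C)(C)C(C)(C)C)c1ccc(OCOC)c(CC=C(C)C)c1OCOC
F8 | step 11 | (3R)-3-[2,4-bis(methoxymethoxy)-3-prenylphenyl]-3-[(tert-butyldimethylsilyl)oxy]-1-[2,4,6-tris(methoxymethoxy)-3,5-diprenylphenyl]propan-1-ol (both C1 epimers) | OC(C[C@@H](O[Si](C)(C)C(C)(C)C)c1ccc(OCOC)c(CC=C(C)C)c1OCOC)c1c(OCOC)c(CC=C(C)C)c(OCOC)c(CC=C(C)C)c1OCOC
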